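With drimane numbering (ring A: C1–C5, C10; ring B: C5–C10; C11 benzylidene carbon), ring B is disconnected at C6–C7 and C5–C10: C5=C6 becomes a dienophile and C7=C8–C9=C10 a diene, linked by the C1–C4 chain. An iminium-catalysed, enantioselective intramolecular Diels–Alder reaction of an acyclic (E)-trienal bearing a (Z)-tetrasubstituted diene therefore closes rings A and B at once and sets C5 and quaternary C10; it exploits the C7/C10 1,4-relationship of ring B, the C8-methyl/C9–C11 substitution (left as a C8=C9 alkene) and the C4 gem-dimethyl tether. The C6 formyl activator is then excised, C8 set by directed hydrogenation, and the aryl unit attached at C11, dehydrated and sulfated.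

Key step: step 5

Remark: aryl positions are numbered C1′ (bonded to C11) to C6′; C2′ and C5′ carry the sulfates, C3′ the formyl group and C4′ the free hydroxyl.
Assumption: aryl hydrogen sulfates are handled as their sodium salts but are drawn as the free acids; the free-acid form of the target is released by cation exchange in the last step.

Step 1
Reactants: 1 but-2-yn-1-ol; 2 isopropenylmagnesium bromide
Product: 4 (2Z)-3-iodo-2-(prop-1-en-2-yl)but-2-en-1-ol, via alkenylmagnesium chelate 3 (not isolated)
Conditions: 2 (2.5 equiv), CuI (10 mol%), THF, 0 °C to reflux; then I2, −78 to 0 °C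
Reagents that add atoms: iodine, II
Why: Hydroxyl-directed anti-carbomagnesiation of a propargylic alcohol places the isopropenyl group on C9 and magnesium on C10 cis to the CH2O arm in a five-membered chelate, so that iodinolysis with retention should give the (Z)-iodide with the C10 methyl cis to the isopropenyl group.

Step 2
Reactants: 5 2,2-dimethylpent-4-enenitrile; 4 (2Z)-3-iodo-2-(prop-1-en-2-yl)but-2-en-1-ol
Product: 7 (5Z)-6-(hydroxymethyl)-2,2,5,7-tetramethylocta-5,7-dienenitrile, via B-alkyl-9-BBN 6 (not isolated)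
Conditions: 5, 9-BBN dimer, THF, 0 °C to rt; then 4, Pd(dppf)Cl2 (5 mol%), AsPh3, Cs2CO3, DMF/H2O, rt
Reagents that add atoms: none
Why: In this B-alkyl Suzuki–Miyaura coupling, anti-Markovnikov hydroboration of the terminal alkene gives a primary alkylborane that should couple with the alkenyl iodide with retention of alkene geometry, the nitrile and free hydroxyl being inert.

Step 3
Reactants: 7 (5Z)-6-(hydroxymethyl)-2,2,5,7-tetramethylocta-5,7-dienenitrile
Product: 8 (5Z)-6-(hydroxymethyl)-2,2,5,7-tetramethylocta-5,7-dienal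
Conditions: i-Bu2AlH (2.5 equiv), CH2Cl2, −78 to −40 °C; then aq. tartaric acid, 0 °C
Reagents that add atoms: water, O
Why: Partial hydride reduction of the α-quaternary nitrile should stop at the N-aluminio imine, which hydrolyses to the aldehyde on work-up while the hydroxyl only consumes one hydride.

Step 4
Reactants: 8 (5Z)-6-(hydroxymethyl)-2,2,5,7-tetramethylocta-5,7-dienal; 9 diethyl [(E)-2-(cyclohexylamino)ethenyl]phosphonate
Product: 11 (2E,7Z)-8-(hydroxymethyl)-4,4,7,9-tetramethyldeca-2,7,9-trienal, via N-cyclohexyl enimine 10 (not isolated)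
Conditions: 9, NaH, THF, 0 °C to rt; then aq. oxalic acid, rt
Reagents that add atoms: water, O
Why: Horner–Wadsworth–Emmons formyl-olefination with the metallated enamine phosphonate should give the (E)-unsaturated imine, and mild acid hydrolysis releases the (E)-enal at a temperature too low for uncatalysed cycloaddition.

Step 5
Reactants: 11 (2E,7Z)-8-(hydroxymethyl)-4,4,7,9-tetramethyldeca-2,7,9-trienal
Product: 12 (1S,4aS,8aS)-4-(hydroxymethyl)-3,4a,8,8-tetramethyl-1,2,4a,5,6,7,8,8a-octahydronaphthalene-1-carbaldehyde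
Conditions: (2S,5S)-5-benzyl-2-tert-butyl-3-methylimidazolidin-4-one (20 mol%), HClO4 (20 mol%), MeCN/H2O 98:2, −10 °C to rt
Reagents that add atoms: none
Why: Reversible condensation of enal 11 with the imidazolidinone gives an (E)-iminium ion whose lowered LUMO lets C5=C6 add across the s-cis diene C7=C8–C9=C10 in a concerted but asynchronous [4+2] cycloaddition that forms C5–C10 and C6–C7 in one operation, and hydrolysis of the product iminium releases 12 and the amine. The closest known reaction type is the imidazolidinone-catalysed enantioselective intramolecular Diels–Alder reaction of (E)-2,7,9-trienals to trans-fused bicycles. Ring B is closed by the [4+2] union of the four-carbon diene and the two-carbon dienophile, and ring A is closed simultaneously as a six-membered ring by the C5–C10 bond, with the C1–C4 tether in a chair and exo to both π-components (the C4 gem-dimethyl group favouring the folded conformer). C5 and C10 are set relative to each other (trans fusion, 5α-H and 10β-methyl) by suprafacial addition through the endo transition state of the (E)-enal, with the tether on the outer and the methyl on the inner position of C10 as fixed by the (Z)-alkene made in steps 1 and 2, and their absolute configuration is set by the catalyst, whose benzyl group is expected to block one face of the iminium so that the diene adds to the Si faces of C6 and C5. The step needs endo over exo selectivity and a single π-face, which the (E)-enal and (Z)-diene geometries of the substrate, secondary orbital overlap and the (2S,5S)-catalyst should secure, whereas the transient 6α-formyl centre is irrelevant because step 6 removes it. The accepted risk is the steric demand of the leading C5–C10 bond between a neopentyl carbon and a fully substituted diene terminus.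

Step 6
Reactants: 12 (1S,4aS,8aS)-4-(hydroxymethyl)-3,4a,8,8-tetramethyl-1,2,4a,5,6,7,8,8a-octahydronaphthalene-1-carbaldehyde
Product: 13 [(4aS,8aS)-2,5,5,8a-tetramethyl-3,4,4a,5,6,7,8,8a-octahydronaphthalen-1-yl]methanol (drim-8-en-11-ol)
Conditions: RhCl(PPh3)3 (1.05 equiv), toluene, 110 °C
Reagents that add atoms: none
Why: In this Tsuji–Wilkinson decarbonylation, oxidative addition of the formyl C–H bond to monovalent rhodium, CO extrusion and reductive elimination replace the formyl group by hydrogen, which erases the C6 centre and should leave the tetrasubstituted alkene and hydroxyl untouched.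

Step 7
Reactants: 13 [(4aS,8aS)-2,5,5,8a-tetramethyl-3,4,4a,5,6,7,8,8a-octahydronaphthalen-1-yl]methanol
Product: 14 [(1S,2S,4aS,8aS)-2,5,5,8a-tetramethyldecahydronaphthalen-1-yl]methanol (8β-methyl, 9β-hydroxymethyl)
Conditions: H2 (50 bar), [Ir(cod)(PCy3)(py)]PF6 (10 mol%), CH2Cl2, rt
Reagents that add atoms: none
Why: In this hydroxyl-directed homogeneous hydrogenation, iridium bound to the C11 hydroxyl should add H2 syn to the α-face, opposite the axial C10 methyl, which sets C8 (8α-H, 8β-methyl) and C9 (9α-H) together.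

Step 8
Reactants: 14 [(1S,2S,4aS,8aS)-2,5,5,8a-tetramethyldecahydronaphthalen-1-yl]methanol
Product: 15 (1S,2S,4aS,8aS)-2,5,5,8a-tetramethyldecahydronaphthalene-1-carbaldehyde
Conditions: triacetoxyperiodinane (DMP), CH2Cl2, rt
Reagents that add atoms: none
Why: Hypervalent-iodine oxidation of the primary alcohol under neutral conditions should give the aldehyde without epimerising C9, whose equatorial 9β-formyl group is also the more stable arrangement.

Step 9
Reactants: 16 2,5-dihydroxybenzaldehyde
Product: 17 2,5-bis(methoxymethoxy)benzaldehyde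
Conditions: MOMCl, i-Pr2NEt, CH2Cl2, 0 °C to rt
Reagents that add atoms: chloromethyl methyl ether, COCCl
Why: Williamson-type O-alkylation of both phenols gives acetal ethers that tolerate organolithium reagents and can later be removed without protic acid.

Step 10
Reactants: 17 2,5-bis(methoxymethoxy)benzaldehyde
Product: 19 2,5-bis(methoxymethoxy)phenol, via aryl formate 18 (not isolated)
Conditions: mCPBA, CH2Cl2, rt; then K2CO3, MeOH, 0 °C
Reagents that add atoms: 3-chloroperoxybenzoic acid, OOC(=O)c1cccc(Cl)c1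
Why: Baeyer–Villiger (Dakin-type) oxidation of the electron-rich benzaldehyde proceeds by aryl migration to the formate, whose methanolysis gives the phenol that becomes the C4′ hydroxyl.

Step 11
Reactants: 19 2,5-bis(methoxymethoxy)phenol
Product: 20 2-hydroxy-3,6-bis(methoxymethoxy)benzaldehyde
Conditions: MgCl2, Et3N, (CH2O)n, MeCN, reflux; then aq. citric acid
Reagents that add atoms: formaldehyde (from paraformaldehyde), C=O
Why: Magnesium-phenoxide-directed ortho-formylation (hydroxymethylation, then hydride transfer to a second formaldehyde) can only occur at the single free ortho position, between the hydroxyl and a methoxymethoxy group.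

Step 12
Reactants: 20 2-hydroxy-3,6-bis(methoxymethoxy)benzaldehyde
Product: 21 5-bromo-2-hydroxy-3,6-bis(methoxymethoxy)benzaldehyde
Conditions: NBS, MeCN, 0 °C
Reagents that add atoms: N-bromosuccinimide, O=C1CCC(=O)N1Br
Why: Electrophilic aromatic bromination should occur para to the free hydroxyl and ortho to a methoxymethoxy group, the only position activated by two oxygens and meta to the formyl group.

Step 13
Reactants: 21 5-bromo-2-hydroxy-3,6-bis(methoxymethoxy)benzaldehyde
Product: 22 5-bromo-3,6-bis(methoxymethoxy)-2-(prop-2-en-1-yloxy)benzaldehyde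
Conditions: allyl bromide, K2CO3, DMF, 40 °C
Reagents that add atoms: allyl bromide, C=CCBr
Why: Williamson etherification of the remaining phenol installs an allyl group that is orthogonal to the methoxymethyl ethers and removable at the end under neutral conditions with zerovalent palladium.

Step 14
Reactants: 22 5-bromo-3,6-bis(methoxymethoxy)-2-(prop-2-en-1-yloxy)benzaldehyde; 15 (1S,2S,4aS,8aS)-2,5,5,8a-tetramethyldecahydronaphthalene-1-carbaldehyde
Product: 25 5-{hydroxy[(1S,2S,4aS,8aS)-2,5,5,8a-tetramethyldecahydronaphthalen-1-yl]methyl}-3,6-bis(methoxymethoxy)-2-(prop-2-en-1-yloxy)benzaldehyde (both C11 epimers), via lithium amino-alkoxide 23 (not isolated), via aryllithium 24 (not isolated)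
Conditions: 22, lithium morpholide (morpholine + n-BuLi), THF, −78 °C; n-BuLi, −78 °C; then 15, −78 to −20 °C; aq. NH4Cl
Reagents that add atoms: none
Why: In situ masking of the aryl aldehyde as its lithium α-amino alkoxide, bromine–lithium exchange and 1,2-addition of the aryllithium to hindered aldehyde 15 form the C11–C1′ bond, and the C11 carbinol centre may form as a mixture because step 15 removes it.

Step 15
Reactants: 25 5-{hydroxy[(1S,2S,4aS,8aS)-2,5,5,8a-tetramethyldecahydronaphthalen-1-yl]methyl}-3,6-bis(methoxymethoxy)-2-(prop-2-en-1-yloxy)benzaldehyde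
Product: 27 5-{(E)-[(2S,4aS,8aS)-2,5,5,8a-tetramethyloctahydronaphthalen-1(2H)-ylidene]methyl}-3,6-bis(methoxymethoxy)-2-(prop-2-en-1-yloxy)benzaldehyde, via sulfamate ester 26 (not isolated)
Conditions: methyl N-(triethylammoniosulfonyl)carbamate (inner salt), toluene, 50 °C
Reagents that add atoms: none
Why: Dehydration through the sulfamate ester, which at this electron-rich benzylic centre should ionise and lose H9 (the only β-hydrogen), is expected to give the conjugated alkene with the aryl group away from quaternary C10, i.e. the (E)-isomer from both carbinol epimers.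

Step 16
Reactants: 27 5-{(E)-[(2S,4aS,8aS)-2,5,5,8a-tetramethyloctahydronaphthalen-1(2H)-ylidene]methyl}-3,6-bis(methoxymethoxy)-2-(prop-2-en-1-yloxy)benzaldehyde
Product: 29 3,6-dihydroxy-2-(prop-2-en-1-yloxy)-5-{(E)-[(2S,4aS,8aS)-2,5,5,8a-tetramethyloctahydronaphthalen-1(2H)-ylidene]methyl}benzaldehyde, via bis(trimethylsilyl) ether 28 (not isolated)
Conditions: TMSOTf, 2,2′-bipyridyl, CH2Cl2, 0 °C to rt; then H2O; product kept under argon
Reagents that add atoms: none
Why: Silyl triflate buffered by 2,2′-bipyridyl converts aryl methoxymethyl ethers into aryl silyl ethers that hydrolyse on aqueous work-up, an acetal cleavage without protic acid that should spare the allyl ether, the aldehyde and the acid-sensitive ortho-hydroxy styrene.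

Step 17
Reactants: 29 3,6-dihydroxy-2-(prop-2-en-1-yloxy)-5-{(E)-[(2S,4aS,8aS)-2,5,5,8a-tetramethyloctahydronaphthalen-1(2H)-ylidene]methyl}benzaldehyde
Product: 30 2-formyl-3-(prop-2-en-1-yloxy)-6-{(E)-[(2S,4aS,8aS)-2,5,5,8a-tetramethyloctahydronaphthalen-1(2H)-ylidene]methyl}-1,4-phenylene bis(hydrogen sulfate)
Conditions: SO3·pyridine (8 equiv), pyridine, 50 °C; then aq. NaHCO3
Reagents that add atoms: sulfur trioxide–pyridine complex, O=S(=O)([O-])[n+]1ccccc1
Why: O-Sulfation of phenols with the sulfur trioxide–pyridine complex should esterify the C2′ and C5′ hydroxyls only, because the C4′ oxygen is blocked as its allyl ether.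

Step 18
Reactants: 30 2-formyl-3-(prop-2-en-1-yloxy)-6-{(E)-[(2S,4aS,8aS)-2,5,5,8a-tetramethyloctahydronaphthalen-1(2H)-ylidene]methyl}-1,4-phenylene bis(hydrogen sulfate)
Product: 31 2-formyl-3-hydroxy-6-{(E)-[(2S,4aS,8aS)-2,5,5,8a-tetramethyloctahydronaphthalen-1(2H)-ylidene]methyl}-1,4-phenylene bis(hydrogen sulfate) (CNP0309628.1)
Conditions: Pd(PPh3)4 (5 mol%), sodium p-toluenesulfinate, THF/MeOH, rt; then Dowex 50W (H+ form), 0 °C
Reagents that add atoms: none
Why: Zerovalent palladium ionises the aryl allyl ether to a π-allyl complex that the sulfinate captures (Tsuji–Trost deallylation), freeing the C4′ phenol under neutral conditions that should leave the aryl sulfates, aldehyde and alkene intact before cation exchange gives the free acid.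

Compound list
1 | but-2-yn-1-ol | CC#CCO | starting material
2 | isopropenylmagnesium bromide (prop-1-en-2-ylmagnesium bromide) | C=C(C)[Mg]Br | starting material
3 | cyclic alkenylmagnesium alkoxide, 3-methyl-4-(prop-1-en-2-yl)-2,5-dihydro-1,2-oxamagnesole | CC1=C(C(C)=C)CO[Mg]1 | intermediate
4 | (2Z)-3-iodo-2-(prop-1-en-2-yl)but-2-en-1-ol | C=C(C)/C(CO)=C(\C)I | intermediate
5 | 2,2-dimethylpent-4-enenitrile | C=CCC(C)(C)C#N | starting material
6 | 5-(9-borabicyclo[3.3.1]nonan-9-yl)-2,2-dimethylpentanenitrile | N#CC(C)(C)CCCB1C2CCCC1CCC2 | intermediate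
7 | (5Z)-6-(hydroxymethyl)-2,2,5,7-tetramethylocta-5,7-dienenitrile | C=C(C)/C(CO)=C(\C)CCCC(C)(C)C#N | intermediate
8 | (5Z)-6-(hydroxymethyl)-2,2,5,7-tetramethylocta-5,7-dienal | C=C(C)/C(CO)=C(\C)CCCC(C)(C)C=O | intermediate
9 | diethyl [(E)-2-(cyclohexylamino)ethenyl]phosphonate | CCOP(=O)(OCC)/C=C/NC1CCCCC1 | starting material
10 | N-cyclohexyl imine of trienal 11 | C=C(C)/C(CO)=C(\C)CCCC(C)(C)/C=C/C=NC1CCCCC1 | intermediate
11 | (2E,7Z)-8-(hydroxymethyl)-4,4,7,9-tetramethyldeca-2,7,9-trienal | C=C(C)/C(CO)=C(\C)CCCC(C)(C)/C=C/C=O | intermediate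
12 | (1S,4aS,8aS)-4-(hydroxymethyl)-3,4a,8,8-tetramethyl-1,2,4a,5,6,7,8,8a-octahydronaphthalene-1-carbaldehyde (6α-formyl-drim-8-en-11-ol) | CC1=C(CO)[C@@]2(C)CCCC(C)(C)[C@@H]2[C@@H](C=O)C1 | intermediate
13 | [(4aS,8aS)-2,5,5,8a-tetramethyl-3,4,4a,5,6,7,8,8a-octahydronaphthalen-1-yl]methanol (drim-8-en-11-ol) | CC1=C(CO)[C@@]2(C)CCCC(C)(C)[C@@H]2CC1 | intermediate
14 | [(1S,2S,4aS,8aS)-2,5,5,8a-tetramethyldecahydronaphthalen-1-yl]methanol | C[C@H]1CC[C@H]2C(C)(C)CCC[C@]2(C)[C@H]1CO | intermediate
15 | (1S,2S,4aS,8aS)-2,5,5,8a-tetramethyldecahydronaphthalene-1-carbaldehyde | C[C@H]1CC[C@H]2C(C)(C)CCC[C@]2(C)[C@H]1C=O | intermediate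
16 | 2,5-dihydroxybenzaldehyde | O=Cc1cc(O)ccc1O | starting material
17 | 2,5-bis(methoxymethoxy)benzaldehyde | O=Cc1cc(OCOC)ccc1OCOC | intermediate
18 | 2,5-bis(methoxymethoxy)phenyl formate | O=COc1cc(OCOC)ccc1OCOC | intermediate
19 | 2,5-bis(methoxymethoxy)phenol | Oc1cc(OCOC)ccc1OCOC | intermediate
20 | 2-hydroxy-3,6-bis(methoxymethoxy)benzaldehyde | O=Cc1c(O)c(OCOC)ccc1OCOC | intermediate
21 | 5-bromo-2-hydroxy-3,6-bis(methoxymethoxy)benzaldehyde | O=Cc1c(O)c(OCOC)cc(Br)c1OCOC | intermediate
22 | 5-bromo-3,6-bis(methoxymethoxy)-2-(prop-2-en-1-yloxy)benzaldehyde | O=Cc1c(OCC=C)c(OCOC)cc(Br)c1OCOC | intermediate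
23 | lithium α-morpholino alkoxide of 22 | [Li]OC(N1CCOCC1)c1c(OCC=C)c(OCOC)cc(Br)c1OCOC | intermediate
24 | aryllithium from 23 (lithium at C1′) | [Li]OC(N1CCOCC1)c1c(OCC=C)c(OCOC)cc([Li])c1OCOC | intermediate
25 | 5-{hydroxy[(1S,2S,4aS,8aS)-2,5,5,8a-tetramethyldecahydronaphthalen-1-yl]methyl}-3,6-bis(methoxymethoxy)-2-(prop-2-en-1-yloxy)benzaldehyde | C[C@H]1CC[C@H]2C(C)(C)CCC[C@]2(C)[C@H]1C(O)c1cc(OCOC)c(OCC=C)c(C=O)c1OCOC | intermediate
26 | N-(methoxycarbonyl)sulfamate ester of 25 | C[C@H]1CC[C@H]2C(C)(C)CCC[C@]2(C)[C@H]1C(OS(=O)(=O)NC(=O)OC)c1cc(OCOC)c(OCC=C)c(C=O)c1OCOC | intermediate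
27 | 5-{(E)-[(2S,4aS,8aS)-2,5,5,8a-tetramethyloctahydronaphthalen-1(2H)-ylidene]methyl}-3,6-bis(methoxymethoxy)-2-(prop-2-en-1-yloxy)benzaldehyde | C[C@H]1CC[C@H]2C(C)(C)CCC[C@]2(C)/C1=C/c1cc(OCOC)c(OCC=C)c(C=O)c1OCOC | intermediate
28 | bis(trimethylsilyl) ether of 29 | C[C@H]1CC[C@H]2C(C)(C)CCC[C@]2(C)/C1=C/c1cc(O[Si](C)(C)C)c(OCC=C)c(C=O)c1O[Si](C)(C)C | intermediate
29 | 3,6-dihydroxy-2-(prop-2-en-1-yloxy)-5-{(E)-[(2S,4aS,8aS)-2,5,5,8a-tetramethyloctahydronaphthalen-1(2H)-ylidene]methyl}benzaldehyde | C[C@H]1CC[C@H]2C(C)(C)CCC[C@]2(C)/C1=C/c1cc(O)c(OCC=C)c(C=O)c1O | intermediate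
30 | 2-formyl-3-(prop-2-en-1-yloxy)-6-{(E)-[(2S,4aS,8aS)-2,5,5,8a-tetramethyloctahydronaphthalen-1(2H)-ylidene]methyl}-1,4-phenylene bis(hydrogen sulfate) | C[C@H]1CC[C@H]2C(C)(C)CCC[C@]2(C)/C1=C/c1cc(OS(=O)(=O)O)c(OCC=C)c(C=O)c1OS(=O)(=O)O | intermediate
31 | 2-formyl-3-hydroxy-6-{(E)-[(2S,4aS,8aS)-2,5,5,8a-tetramethyloctahydronaphthalen-1(2H)-ylidene]methyl}-1,4-phenylene bis(hydrogen sulfate) | C[C@H]1CC[C@H]2C(C)(C)CCC[C@]2(C)/C1=C/c1cc(OS(=O)(=O)O)c(O)c(C=O)c1OS(=O)(=O)O | target

Total step count: 18. Longest linear sequence: 13 steps (steps 1–8, then 14–18); the aryl branch is steps 9–13.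

Steps most likely to fail

1. Step 5 (key cycloaddition). The iminium may not turn over because the leading C5–C10 bond joins a neopentyl carbon to a fully substituted diene terminus; acid-promoted decomposition of the dienyl carbinol or an uncatalysed pathway could also erode enantiomeric purity. The fallback keeps the disconnection but uses an oxazolidinone auxiliary and a Lewis acid. It sets out from aldehyde 8, which is condensed (LiCl, i-Pr2NEt, MeCN) with (4S)-4-benzyl-3-[(diethoxyphosphoryl)acetyl]-1,3-oxazolidin-2-one to give the (E)-N-trienoyl oxazolidinone F1. Me2AlCl (2.5 equiv, CH2Cl2, −30 °C) should form the chelated cationic imide, whose benzyl group shields one face of the s-cis enoyl unit, and the endo cycloadduct F2 would be separated from minor diastereomers. LiOH/H2O2 cleaves the auxiliary to carboxylic acid F3, and photoredox hydrodecarboxylation (9-mesityl-10-phenylacridinium tetrafluoroborate, (PhS)2, i-Pr2NEt, blue light) returns to the route at 13.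

2. Step 7 (directed hydrogenation). The iridium catalyst may fail to bind and reduce the shielded tetrasubstituted C8=C9 alkene, or may isomerise the allylic alcohol instead. The fallback moves the alkene to an unhindered position first. It sets out from 13, which is oxidised with MnO2 to the conjugated aldehyde F4. γ-Deprotonation with KN(SiMe3)2 (THF, −78 °C) at the C8 methyl group cis to the formyl group, then kinetic α-protonation with AcOH, should give the deconjugated aldehyde F5 with an exocyclic C8=CH2 alkene. This 1,1-disubstituted alkene is hydrogenated (H2, Pd/C, EtOAc) from the α-face, opposite the C10 methyl, and the sequence returns to the route at 15.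

3. Step 15 (dehydration). The benzylic cation may be captured by the neighbouring methoxymethoxy oxygen, may suffer a 1,2-hydride shift that moves the alkene into ring B, or may give an E/Z mixture. The fallback forms the alkene by cross-coupling without a cation. It sets out from 15 and 22: aldehyde 15 is converted (KN(SiMe3)2, PhNTf2, THF, −78 °C) into the (E)-enol triflate F6, with the triflate oxygen away from quaternary C10. Bromide 22 is borylated (B2pin2, Pd(dppf)Cl2, KOAc, dioxane) to the arylboronate F7. Suzuki–Miyaura coupling of F6 with F7 (Pd(dppf)Cl2, K3PO4, THF/H2O, rt to 40 °C, kept mild to spare the allyl ether) should proceed with retention of alkene geometry and returns to the route at 27, bypassing 25.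

Further compounds
F1 | step 5 | (4S)-4-benzyl-3-[(2E,7Z)-8-(hydroxymethyl)-4,4,7,9-tetramethyldeca-2,7,9-trienoyl]-1,3-oxazolidin-2-one | C=C(C)/C(CO)=C(\C)CCCC(C)(C)/C=C/C(=O)N1[C@@H](Cc2ccccc2)COC1=O
F2 | step 5 | (4S)-4-benzyl-3-{[(1S,4aS,8aS)-4-(hydroxymethyl)-3,4a,8,8-tetramethyl-1,2,4a,5,6,7,8,8a-octahydronaphthalen-1-yl]carbonyl}-1,3-oxazolidin-2-one | CC1=C(CO)[C@@]2(C)CCCC(C)(C)[C@@H]2[C@H](C1)C(=O)N4[C@@H](Cc3ccccc3)COC4=O
F3 | step 5 | (1S,4aS,8aS)-4-(hydroxymethyl)-3,4a,8,8-tetramethyl-1,2,4a,5,6,7,8,8a-octahydronaphthalene-1-carboxylic acid | CC1=C(CO)[C@@]2(C)CCCC(C)(C)[C@@H]2[C@H](C1)C(=O)O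
F4 | step 7 | (4aS,8aS)-2,5,5,8a-tetramethyl-3,4,4a,5,6,7,8,8a-octahydronaphthalene-1-carbaldehyde (drim-8-en-11-al) | CC1=C(C=O)[C@@]2(C)CCCC(C)(C)[C@@H]2CC1
F5 | step 7 | (1S,4aS,8aS)-5,5,8a-trimethyl-2-methylidenedecahydronaphthalene-1-carbaldehyde | C=C1CC[C@H]2C(C)(C)CCC[C@]2(C)[C@H]1C=O
F6 | step 15 | (E)-[(2S,4aS,8aS)-2,5,5,8a-tetramethyloctahydronaphthalen-1(2H)-ylidene]methyl trifluoromethanesulfonate | C[C@H]1CC[C@H]2C(C)(C)CCC[C@]2(C)/C1=C/OS(=O)(=O)C(F)(F)F
F7 | step 15 | 3,6-bis(methoxymethoxy)-2-(prop-2-en-1-yloxy)-5-(4,4,5,5-tetramethyl-1,3,2-dioxaborolan-2-yl)benzaldehyde | O=Cc1c(OCC=C)c(OCOC)cc(B2OC(C)(C)C(C)(C)O2)c1OCOC
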